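A one-step world has one clock, and a flask's state can be read off its minutes. The steps offered here have at least two clocks: X may turn into Z by itself, but X may go on to Q by meeting D.

| flask | E | D | remark | time |
|---|---|---|---|---|
| ochre | 2 mM | 43 mM | run made earlier |  |
| violet | 2 mM | 14 mM | run made earlier |  |
| south | 2.0 mM | 28.8 mM |  | 15 min |
| east | 5.0 mM | 28.8 mM |  | 15 min |
| south-west | 15 mM | 28.8 mM |  | 15 min |
| north-west | 50 mM | 28.8 mM |  | 15 min |
| north-east | 150 mM | 28.8 mM |  | 15 min |

| run | time / min | X / % | Q / % | Z / % |
|---|---|---|---|---|
| ochre | 1.00 | 41 | 11 | 7 |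
| ochre | 3.00 | 26 | 49 | 13 |
| ochre | 6.00 | 6 | 65 | 20 |
| ochre | 10.0 | 4 | 80 | 14 |
| violet | 0.667 | 20 | 0 | 0 |
| violet | 1.50 | 30 | 4 | 5 |
| violet | 4.00 | 32 | 15 | 19 |
| violet | 10.0 | 17 | 36 | 21 |

(scatter of a reading: 2 percentage points)

- what may be going on: D + X -> Q + J; E + D -> L + J; D + L -> Q + J; X <-> Z; E + D <-> X + J
- "hardly changes" means that all values lie within two and a half points (for a concentration: within two and a half percent of the largest)

- share of X in all that became X or Q or Z for south, east, south-west, north-west, north-east, in this order
- how that number moves from the first to the last of them (falls, then rises / hardly changes / falls all the way / rises, then falls / rises all the way)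

So I reckoned in D-minutes for south:

dose = 28.8 mM × 15 min = 25.9 M·s

This is the dose of D, the D concentration summed over the minutes; with D steady it is charge times time.

I watched the ochre run in slow motion. In the first instants E meets D, and the readings after 1.00 min put 59.0% of the ochre flask's E in X, Q and Z together, with X at 41%. Read as a one-way step, that gives

k = 0.346 M⁻¹ s⁻¹.

In the middle, at 3.00 min, ochre's Q stood at 49% against X at 26% and Z at 13%. At the end, 10.0 min, its dose of 25.8 M·s matched south's, with the same E charge, which can take at most 4.00 mM of D. So I gave south the share in ochre's last reading: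

share = 4.08%

At the other end, in north-east, D is the limiting reagent, 28.8 mM against 150 mM of E. If the first step ran one way, D's dose would stop near 0.556 M·s, less than ochre's first dose, where Q was still 11%. So I expected little Q in north-east, and a share near ochre's late X/(X+Z), 22.2%, a reading with scatter 2 percentage points.

The forecast gave 5%, 9%, 20%, 35%, 38%, so rises all the way, saying “the X/Z equilibrium sets the share at about 38%”. My top end stood lower than the forecast's.

The flask gave 5.45%, 6.84%, 8.64%, 8.97%, 9.63%: rises all the way.

    D + X → Q + J (k = 0.176 M⁻¹ s⁻¹)
    E + D → L + J (k = 0.0201 M⁻¹ s⁻¹)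
    D + L → Q + J (k = 0.427 M⁻¹ s⁻¹)
    X ⇌ Z (K = 1.60, k = 0.00306 s⁻¹)
    E + D ⇌ X + J (K = 0.201, k = 0.413 M⁻¹ s⁻¹)

At 15.0 min, north-east held, in percent of the E charged, Q at 5.76% beside X at 0.900% and Z at 2.68%. South-west kept 53.1% of its D at 7.50 min and 43.0% at 15.0 min. Weighting start, middle and end as Simpson does, its dose comes to 15.3 M·s, close to ochre's charge times time, 15.5 M·s at 6.00 min. Q's part of X, Q and Z was 71.4% in that ochre reading and 72.0% in south-west.

The numbers in the tables are simulated with made-up constants; scatter was added.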